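## Retrosynthetic overview

- The target is (−)-epicatechin-(4β→8)-(−)-epiafzelechin. The last C–C bond, C4 (ring C) to C8 (ring D), is cut the way proanthocyanidins grow in the plant: an epicatechin C4 carbocation (extension unit) captured by free epiafzelechin (starter unit). Only the electrophile carries benzyl ethers.
- Electrophile: (−)-epicatechin → tetrabenzyl ether → one-pot DDQ oxidation of C4–H and capture of the cation by epiafzelechin. C2 and C3 come from the chiral pool; C4 is set in the coupling, anti to the 3-OH.
- Nucleophile: kaempferol → pelargonidin (flavylium) → an anthocyanidin-reductase-like double hydride transfer with dynamic kinetic resolution, which sets the cis-(2R,3R) pair in one step from a flat precursor.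
- Rings: none is closed in the flask. Rings A/C/B arrive intact with epicatechin and rings D/F/E with kaempferol (both chalcone-derived C6–C3–C6 units). Ring F is taken from pyranone to pyrylium to saturated pyran first, then the two chromans are joined, then the benzyl groups are removed.

Assumption: nutraceutical-grade kaempferol and (−)-epicatechin count as cheap commercial materials; the enantiomer of the catalyst that gives the (2R,3R) sense in step 2 is to be established in a trial run.

## Route

Step 1
Reactants: 1 kaempferol (3,5,7-trihydroxy-2-(4-hydroxyphenyl)chromen-4-one)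
Product: 2 pelargonidin chloride (3,5,7-trihydroxy-2-(4-hydroxyphenyl)chromenylium chloride)
Conditions: Zn(Hg), 3% HCl in MeOH, rt, 15 min
Reagents that add atoms: hydrogen chloride, Cl (supplies the chloride counter-ion)
Why: Clemmensen-type reduction: zinc delivers two electrons to the protonated C4 carbonyl and the acid then expels the C4 oxygen as water, leaving the aromatic flavylium (known flavonol-to-anthocyanidin reduction, modest yield); no stereocentre is involved.

Step 2
Reactants: 2 pelargonidin chloride
Product: 5 (−)-epiafzelechin [(2R,3R)-2-(4-hydroxyphenyl)chromane-3,5,7-triol; 2,3-cis], via 4H-flav-2-en-3-ol 3 (not isolated), via flavan-3-one 4 (not isolated)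
Conditions: RuCl(TsDPEN)(p-cymene) (2 mol %, whichever enantiomer leads to the (2R,3R) product), HCO2H/Et3N 5:2, DMF, 30 °C, Ar
Reagents that add atoms: none
Why: Proposed new method: the flavylium takes a first hydride from Ru–H at C4 to give enol 3, which ketonises to 4; the C2–H of 4 (α to C=O, benzylic, α-oxygenated) epimerises fast through 3 under Et3N, so the chiral Ru–H reduces only the matched (2R)-ketone on the face anti to the 2-aryl group (dynamic kinetic resolution) and sets C2 and C3 together as cis-(2R,3R), an abiotic copy of the two-hydride anthocyanidin reductase step; the closest known reaction types are Noyori–Ikariya asymmetric transfer hydrogenation of cyclic iminium and heteroaromatic cations and the cis-selective hydrogenative dynamic kinetic resolution of 2-arylcycloalkanones.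

Step 3
Reactants: 6 (−)-epicatechin [(2R,3R)-2-(3,4-dihydroxyphenyl)chromane-3,5,7-triol]
Product: 7 5,7,3',4'-tetra-O-benzyl-(−)-epicatechin [(2R,3R); four phenols as benzyl ethers, 3-OH free]
Conditions: BnBr (4.4 equiv), K2CO3 (4.4 equiv), DMF, 0 °C → rt, Ar
Reagents that add atoms: benzyl bromide, BrCc1ccccc1
Why: Williamson ether synthesis: K2CO3 deprotonates only the four phenols, not the secondary 3-OH, and the mild base at room temperature leaves C2 and C3 untouched.

Step 4
Reactants: 7 5,7,3',4'-tetra-O-benzyl-(−)-epicatechin; 5 (−)-epiafzelechin (2 equiv, excess recovered)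
Product: 10 5,7,3',4'-tetra-O-benzyl-epicatechin-(4β→8)-epiafzelechin (upper unit benzylated; lower unit free; new C4–C8 bond β), via C4 flavanyl cation 8 (not isolated), via C4 ethoxyethyl ether 9 (not isolated)
Conditions: DDQ (1.0 equiv, in portions), 2-ethoxyethanol (3 equiv), CH2Cl2, rt, 2 h; filter off DDQH2 under Ar; then 5 (2 equiv) in THF, Yb(OTf)3 (0.2 equiv), 0 °C → rt
Reagents that add atoms: none
Why: Proposed new method: DDQ abstracts hydride from C4, the position activated by the trioxygenated ring A, to give cation 8, which 2-ethoxyethanol holds as the 4β ether 9 until the oxidant is used up, so that the free polyphenol 5 never meets DDQ; Yb(OTf)3 then ionises the C4–O bond of 9 again, and the free phloroglucinol-type ring D of 5, far more nucleophilic than any benzylated ring, attacks through C8 on the β-face anti to the 3-OH and 2-aryl groups (Friedel–Crafts alkylation mirroring extension-unit capture in proanthocyanidin biosynthesis), which sets the 4β interflavan bond, with C8 expected over C6 by about 4:1 or better and the minor isomer removed by chromatography; the two halves are known separately (DDQ C4-alkoxylation of benzylated flavan-3-ols and Lewis-acid coupling of the isolated C4 ethers), only running them in one flask is new, and the closest known one-pot reaction type is DDQ cross-dehydrogenative coupling of benzylic ethers with electron-rich arenes.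

Step 5
Reactants: 10 5,7,3',4'-tetra-O-benzyl-epicatechin-(4β→8)-epiafzelechin
Product: 11 (−)-epicatechin-(4β→8)-(−)-epiafzelechin [upper unit (2R,3R,4R), lower unit (2R,3R)], the target CNP0299023.1
Conditions: H2 (1 atm), Pd(OH)2/C, THF/MeOH/H2O 20:1:1, rt
Reagents that add atoms: none
Why: Heterogeneous hydrogenolysis cleaves the four aryl benzyl ethers, while the C4–C8 diarylmethine bond and all five stereocentres are untouched under neutral conditions.

## Compound list

1 | kaempferol | O=c1c(O)c(-c2ccc(O)cc2)oc2cc(O)cc(O)c12 | starting material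
2 | pelargonidin chloride | Oc1ccc(-c2[o+]c3cc(O)cc(O)c3cc2O)cc1.[Cl-] | intermediate
3 | 2-(4-hydroxyphenyl)-4H-chromene-3,5,7-triol (4H-flav-2-en-3-ol; no stereocentre) | OC1=C(c2ccc(O)cc2)Oc2cc(O)cc(O)c2C1 | intermediate (not isolated)
4 | 5,7-dihydroxy-2-(4-hydroxyphenyl)chroman-3-one (flavan-3-one; C2 epimers interconvert, drawn without configuration) | O=C1Cc2c(O)cc(O)cc2OC1c1ccc(O)cc1 | intermediate (not isolated)
5 | (−)-epiafzelechin, (2R,3R) | Oc1ccc([C@H]2Oc3cc(O)cc(O)c3C[C@H]2O)cc1 | intermediate
6 | (−)-epicatechin, (2R,3R) | C1c2c(O)cc(O)cc2O[C@H](c2ccc(O)c(O)c2)[C@@H]1O | starting material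
7 | 5,7,3',4'-tetra-O-benzyl-(−)-epicatechin, (2R,3R) | C1c2c(OCc3ccccc3)cc(OCc3ccccc3)cc2O[C@H](c2ccc(OCc3ccccc3)c(OCc3ccccc3)c2)[C@@H]1O | intermediate
8 | C4 flavanyl cation of 7 (C2 and C3 as in 7; charge delocalised into ring A) | [CH+]1c2c(OCc3ccccc3)cc(OCc3ccccc3)cc2O[C@H](c2ccc(OCc3ccccc3)c(OCc3ccccc3)c2)[C@@H]1O | intermediate (not isolated)
9 | 4β-(2-ethoxyethoxy)-5,7,3',4'-tetra-O-benzyl-(−)-epicatechin, (2R,3R,4S); new ether trans to the 3-OH | CCOCCO[C@H]1c2c(OCc3ccccc3)cc(OCc3ccccc3)cc2O[C@H](c2ccc(OCc3ccccc3)c(OCc3ccccc3)c2)[C@@H]1O | intermediate (not isolated)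
10 | 5,7,3',4'-tetra-O-benzyl-epicatechin-(4β→8)-epiafzelechin (interflavan bond β, trans to the upper 3-OH; same C4 geometry as 11) | Oc1ccc([C@H]2Oc3c(c(O)cc(O)c3[C@H]3c4c(OCc5ccccc5)cc(OCc5ccccc5)cc4O[C@H](c4ccc(OCc5ccccc5)c(OCc5ccccc5)c4)[C@@H]3O)C[C@H]2O)cc1 | intermediate
11 | (−)-epicatechin-(4β→8)-(−)-epiafzelechin, upper (2R,3R,4R), lower (2R,3R) | Oc1ccc([C@H]2Oc3c(c(O)cc(O)c3[C@H]3c4c(O)cc(O)cc4O[C@H](c4ccc(O)c(O)c4)[C@@H]3O)C[C@H]2O)cc1 | target

## Step count and risks

Total steps: 5. Longest linear sequence: 4 steps (1 → 2 → 5 → 10 → 11); the other branch (6 → 7 → 10 → 11) is 3 steps.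

The three steps most likely to fail, in order:

First, step 2 (asymmetric double hydride transfer). The level of induction is unproven, and ketone 4 could self-condense through its C3–C4 enol before it is reduced. Fallback, setting out from 2: hydrogenation (H2, PtO2, EtOH, rt) gives the racemic cis-flavan-3-ol, that is 5 together with its mirror image ent-epiafzelechin F1. The racemate is taken through step 4 as it stands. The single-enantiomer cation 8 turns it into 10 and the diastereomer 5,7,3',4'-tetra-O-benzyl-epicatechin-(4β→8)-ent-epiafzelechin F2. Chromatographic removal of the latter brings the route back at 10, so the upper unit serves as the resolving agent.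

Second, step 4 (one-flask oxidation and coupling with the unprotected nucleophile). Leftover DDQ may oxidise 5 or 10, conversion of 7 with only one equivalent of DDQ may be incomplete, and the C6-linked isomer or double alkylation of ring D may erode the yield. Fallback, setting out from 5, with the electrophile made apart: 7 is oxidised on its own (DDQ 2 equiv, 2-ethoxyethanol, CH2Cl2, rt) and ether 9 is isolated by chromatography. Benzylation of 5 (BnBr, K2CO3, DMF) gives 5,7,4'-tri-O-benzyl-(−)-epiafzelechin F3, in which ring D reacts only at C8. Coupling of F3 (in excess) with 9 (TMSOTf, CH2Cl2, −78 °C) gives hepta-O-benzyl-epicatechin-(4β→8)-epiafzelechin F4. Hydrogenolysis under the conditions of step 5 comes back to the route at 11.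

Third, step 1 (zinc reduction). Low yield and over-reduction past the flavylium stage are likely. Fallback, setting out from 1: peracetylation (Ac2O, pyridine) gives the THF-soluble 3,5,7,4'-tetra-O-acetylkaempferol F5. LiAlH4 (THF, 0 °C) then adds hydride to the C4 carbonyl and strips the acetates. Quenching into methanolic HCl dehydrates the C4 alcohol to the flavylium and comes back to the route at 2.

## Further compounds

F1 | step 2 | ent-epiafzelechin, (2S,3S)-2-(4-hydroxyphenyl)chromane-3,5,7-triol | Oc1ccc([C@@H]2Oc3cc(O)cc(O)c3C[C@@H]2O)cc1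
F2 | step 2 | 5,7,3',4'-tetra-O-benzyl-epicatechin-(4β→8)-ent-epiafzelechin | Oc1ccc([C@@H]2Oc3c(c(O)cc(O)c3[C@H]3c4c(OCc5ccccc5)cc(OCc5ccccc5)cc4O[C@H](c4ccc(OCc5ccccc5)c(OCc5ccccc5)c4)[C@@H]3O)C[C@@H]2O)cc1
F3 | step 4 | 5,7,4'-tri-O-benzyl-(−)-epiafzelechin, (2R,3R) | C(c1ccccc1)Oc1ccc([C@H]2Oc3cc(OCc4ccccc4)cc(OCc4ccccc4)c3C[C@H]2O)cc1
F4 | step 4 | hepta-O-benzyl-epicatechin-(4β→8)-epiafzelechin (all seven phenols benzylated, both 3-OH free) | C(c1ccccc1)Oc1ccc([C@H]2Oc3c(c(OCc4ccccc4)cc(OCc4ccccc4)c3[C@H]3c4c(OCc5ccccc5)cc(OCc5ccccc5)cc4O[C@H](c4ccc(OCc5ccccc5)c(OCc5ccccc5)c4)[C@@H]3O)C[C@H]2O)cc1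
F5 | step 1 | 3,5,7,4'-tetra-O-acetylkaempferol | CC(=O)Oc1ccc(-c2oc3cc(OC(C)=O)cc(OC(C)=O)c3c(=O)c2OC(C)=O)cc1
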